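The constants were set for the occasion, and the outcome is calculated.

A ratio of charges caps these flasks. Coupling partner over starting material is Y = 50.0 %, the ceiling on target in percent of the starting material charged: each turn of the catalyst spends one of each and gives one target, and coupling partner, charged at less than starting material, is the limiting reagent.

| flask | starting material | coupling partner | free catalyst | time | remark |
|---|---|---|---|---|---|
| green | 0.010 M | 5.00 mM | 0.15 mM | 2.5 d | everything together at the start |
| amber | 0.010 M | 5.00 mM (fed, over 12 h) | 0.15 mM | 2.5 d | all else is in the flask from the start; the feed brings no volume worth counting |
| grey | 0.010 M (fed, over 12 h) | 5.00 mM | 0.15 mM | 2.5 d | all else is in the flask from the start; the feed brings no volume worth counting |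

1. the best flask by amount of target, in percent of the starting material charged; "all alike" if 1.5 percentage points covers them all (green / amber / grey / all alike)
2. amount of target at the end, in percent of the starting material charged, green
3. amount of target at the end, in percent of the starting material charged, amber
4. amount of target at the end, in percent of the starting material charged, grey

    catalyst intermediate A ⇌ catalyst intermediate B (K1 = 0.360, k1 = 0.114 min⁻¹)
    catalyst intermediate C ⇌ catalyst intermediate D (K2 = 0.426, k2 = 0.106 min⁻¹)
    catalyst intermediate D → free catalyst + target (k3 = 0.0431 min⁻¹)
    starting material + catalyst intermediate B → catalyst intermediate C (k4 = 384 M⁻¹ min⁻¹)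
    free catalyst + target ⇌ idle complex (K5 = 859 M⁻¹, k5 = 0.239 M⁻¹ min⁻¹)
    coupling partner + free catalyst → catalyst intermediate A (k6 = 117 M⁻¹ min⁻¹)

Y is the upper bound, and the lower bound comes from the time of a turn, from free catalyst through catalyst intermediates A, B, C and D and back. Adding the step times, with the two ways back counted and starting material at its lowest, 5.00 mM, gives τ = 97.8 min, so turnover is about 0.00153 mM min⁻¹. As coupling partner falls, free catalyst waits longer for it. At worst, idle complex in equilibrium with target at the full 5.00 mM stretches that wait by a factor 5.29. Integrated, this pessimistic round brings green's coupling partner down to 0.625 mM in 2.42 d, inside 2.5 d, so by this reckoning green makes at least 43.8 %, with 1.98 h to spare.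

Both feeds outrun the round: amber's brings 0.00694 mM min⁻¹ and grey's 0.0139 mM min⁻¹. The fed reagent reaches the level where its step takes as long as τ within 12.6 min in amber and 7.24 min in grey, less than the spare time. Amber's delay is worth 0.19 percentage points of target, less than the margin, so this reckoning expects the flasks to count as equal.

The forecast gives 46.6 % for green, 46.3 % for amber and 46.4 % for grey, verdict all alike, holding that “the slow idle complex bites only at the very end when coupling partner runs low”. Its numbers lie inside the bracket.

The flasks give 49.2 % for green, 48.7 % for amber and 48.9 % for grey: all alike. The spread of 0.50 points is inside the margin, and green stands above both fed flasks.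

At 1.25 d green's round was running with catalyst intermediate C, the resting state, holding 62.3 % of the catalyst and free catalyst 3.81 %, while coupling partner stood at 43.5 % of its charge. By 2.50 d green's coupling partner was down to 0.727 %, its free catalyst had risen to 46.8 % and its idle complex to 22.4 %, with its target 0.80 points under Y. For grey's neighbour with 0.0060 M of starting material, the same ratio gives a ceiling of 83.3 %, and that flask reached 80.6 %.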